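## Retrosynthetic overview

1. Feature: in each chroman the benzene ring C4a–C5–C6–C7–C8–C8a alternates oxygen-bearing carbons (C5, C7, C8a) with carbon-bearing ones (C4a, C6, C8). This is the imprint of an oxygenated diene C8a=C4a–C5=C6 joined to an alkoxy ynone C7≡C8–C(=O)R.
2. Endgame: the two 7-hydroxyls are unmasked last from 2-(trimethylsilyl)ethyl ethers with fluoride.
3. Key disconnection: C6–C7 and C8–C8a in both halves at once, back to a bis-diene on the bridge carbon and two molecules of an (R)-alkoxy ynone. The pyran rings are made first (as delta-lactones) and the two benzene rings second.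
4. Bis-diene: 6-methylheptanal and malonate give 3-(5-methylhexyl)glutaric acid, which goes on to the bis-Weinreb amide, acylation of two lactone enolates, O5-silylation and O-phosphorylation at C8a.
5. Ynone: (R)-2-methylbutanoic acid, the source of both stereocentres, as its Weinreb amide, plus a lithium alkoxyacetylide made from trichloroethene.

Key step: step 11

Remark on numbering and stereochemistry: chroman numbering (O1, C2 … C8a) is used for all intermediates. With both side chains (R), the two arms on the bridge carbon are identical, so that carbon is not a stereocentre.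

Remark on the group at C8a: adducts of 1-alkoxy-1-silyloxy dienes with alkynes are known to aromatize by loss of the alkoxy group. Here that would open the pyran ring, so the ketene acetal oxygen carries diphenyl phosphate, a nucleofuge that cannot collapse to a carbonyl group.

Remark on the group at O7: a boron halide held by the ketone would also be directed to the tertiary O1–C2 bond, which is ortho to the same ketone. The alkynyl ether is therefore fluoride-labile rather than a simple alkyl ether.

## Route

Step 1
Reactants: 1 6-methylheptanal; 2 diethyl malonate (2.2 equiv)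
Product: 4 tetraethyl 2-(5-methylhexyl)propane-1,1,3,3-tetracarboxylate, via alkylidene malonate 3 (not isolated)
Conditions: piperidine, AcOH (cat.), toluene, Dean–Stark, reflux; then NaOEt (cat.), EtOH, 23 °C
Reagents that add atoms: none
Why: Knoevenagel condensation followed by Michael addition of a second malonate is the classical entry to 3-substituted glutaric acids, and no stereocentre arises because the two malonyl arms are identical.

Step 2
Reactants: 4 tetraethyl 2-(5-methylhexyl)propane-1,1,3,3-tetracarboxylate
Product: 6 3-(5-methylhexyl)pentanedioic acid, via tetracarboxylic acid 5 (not isolated)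
Conditions: 6 M aq HCl, reflux
Reagents that add atoms: water O
Why: Acidic ester hydrolysis and twofold malonic acid decarboxylation should leave one carboxymethyl arm on each side of the future bridge carbon.

Step 3
Reactants: 6 3-(5-methylhexyl)pentanedioic acid
Product: 8 N,N'-dimethoxy-N,N'-dimethyl-3-(5-methylhexyl)pentanediamide, via glutaryl dichloride 7 (not isolated)
Conditions: (COCl)2, DMF (cat.), CH2Cl2, 0 → 23 °C; concentrate; MeNHOMe·HCl, pyridine, CH2Cl2, 0 °C
Reagents that add atoms: oxalyl chloride O=C(Cl)C(=O)Cl (chlorine of 7); N,O-dimethylhydroxylamine hydrochloride CNOC.Cl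
Why: Acid chloride formation and amidation give the bis-Weinreb amide, which is preferred to the dichloride as acyl donor because a monoacylated enolate cannot cyclize onto the second amide terminus.

Step 4
Reactants: 9 ethyl 5-oxohexanoate
Product: 11 6,6-dimethyloxan-2-one, via bromomagnesium alkoxide 10 (not isolated)
Conditions: MeMgBr (1.05 equiv), THF, −78 → 0 °C; 1 M aq HCl
Reagents that add atoms: methylmagnesium bromide C[Mg]Br
Why: Grignard addition is faster at the ketone than at the ester at low temperature, and the tertiary alkoxide lactonizes spontaneously to the six-membered ring that becomes the pyran ring.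

Step 5
Reactants: 11 6,6-dimethyloxan-2-one (2.6 equiv); 8 N,N'-dimethoxy-N,N'-dimethyl-3-(5-methylhexyl)pentanediamide
Product: 14 3,3'-[3-(5-methylhexyl)pentanedioyl]bis(6,6-dimethyloxan-2-one), via lithium lactone enolate 12 (not isolated), via dilithium bis-hemiaminal alkoxide 13 (not isolated)
Conditions: LiN(iPr)2 (2.6 equiv), THF, −78 °C; 8, −78 → −30 °C; AcOH, THF, −78 °C
Reagents that add atoms: none
Why: In this crossed Claisen-type acylation by a Weinreb amide the chelated adduct 13 persists until the quench, so proton exchange with the acidic product and ring closure across the glutaryl chain are both excluded, and the labile C4a stereocentres are erased in step 6.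

Step 6
Reactants: 14 3,3'-[3-(5-methylhexyl)pentanedioyl]bis(6,6-dimethyloxan-2-one)
Product: 15 3,3'-[3-(5-methylhexyl)-1,5-bis(trimethylsilyloxy)pentane-1,5-diylidene]bis(6,6-dimethyloxan-2-one)
Conditions: Me3SiCl, Et3N, toluene, 23 °C; filtration under Ar
Reagents that add atoms: chlorotrimethylsilane C[Si](C)(C)Cl
Why: Amine-mediated O-silylation of the strongly enolized 2-acyl lactone, the usual first stage in making 1,3-dioxygenated dienes from beta-keto esters, places silicon on O5 only.

Step 7
Reactants: 15 3,3'-[3-(5-methylhexyl)-1,5-bis(trimethylsilyloxy)pentane-1,5-diylidene]bis(6,6-dimethyloxan-2-one)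
Product: 17 tetraphenyl {[(1Z,4Z)-3-(5-methylhexyl)-1,5-bis(trimethylsilyloxy)penta-1,4-diene-1,5-diyl]bis(6,6-dimethyl-5,6-dihydro-4H-pyran-3,2-diyl)} bis(phosphate), via dilithium bis-dienolate 16 (not isolated)
Conditions: LiN(iPr)2 (2.1 equiv), THF, −78 °C; (PhO)2P(O)Cl (2.1 equiv), DMPU, −78 → 0 °C; pentane, filtration under Ar, used without chromatography
Reagents that add atoms: diphenyl chlorophosphate O=P(Cl)(Oc1ccccc1)Oc1ccccc1
Why: Gamma-deprotonation of the 3-silyloxy enoate at C6 gives the extended enolate, which the hard chlorophosphate traps on the lactone oxygen as in the established preparation of lactone-derived ketene acetal phosphates, while allylic 1,3-strain places the bridge carbon trans to C4a, giving (Z) enol ethers.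

Step 8
Reactants: 18 2-(trimethylsilyl)ethanol; 19 trichloroethene
Product: 22 [2-(1,2-dichloroethenyloxy)ethyl]trimethylsilane, via sodium alkoxide 20 (not isolated), via dichloroethyne 21 (not isolated)
Conditions: NaH, THF, 0 °C; 19, 0 → 40 °C
Reagents that add atoms: none
Why: In the classical alkoxide/trichloroethene reaction dehydrochlorination releases dichloroethyne, to which the alkoxide adds, and the sodium salt is chosen because potassium beta-silyl alkoxides are more prone to Peterson-type loss of ethene.

Step 9
Reactants: 23 (R)-2-methylbutanoic acid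
Product: 25 (R)-N-methoxy-N,2-dimethylbutanamide, via acyl imidazole 24 (not isolated)
Conditions: 1,1'-carbonyldiimidazole, CH2Cl2, 0 → 23 °C; MeNHOMe·HCl, 23 °C
Reagents that add atoms: 1,1'-carbonyldiimidazole O=C(n1ccnc1)n1ccnc1 (imidazolyl group of 24); N,O-dimethylhydroxylamine hydrochloride CNOC.Cl
Why: Acyl imidazole activation and aminolysis (Weinreb amide formation) need neither strong base nor a ketene-forming amine, so the alpha stereocentre should be retained.

Step 10
Reactants: 22 [2-(1,2-dichloroethenyloxy)ethyl]trimethylsilane (1.3 equiv); 25 (R)-N-methoxy-N,2-dimethylbutanamide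
Product: 29 (R)-4-methyl-1-[2-(trimethylsilyl)ethoxy]hex-1-yn-3-one, via chloroalkynyl ether 26 (not isolated), via lithium alkoxyacetylide 27 (not isolated), via lithium hemiaminal alkoxide 28 (not isolated)
Conditions: n-BuLi (2.6 equiv), THF, −78 → −40 °C; 25, −78 → −10 °C; inverse quench into cold 0.5 M aq HCl, rapid extraction; Et3N-deactivated silica
Reagents that add atoms: none
Why: Dehydrochlorination and chlorine–lithium exchange give the acetylide, the Weinreb ketone synthesis stops at the ynone through chelate 28, and the weakly basic acetylide does not enolize the amide, so the (R) centre is carried over.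

Step 11
Reactants: 17 bis(1-phosphoryloxy-3-silyloxy diene); 29 (R)-4-methyl-1-[2-(trimethylsilyl)ethoxy]hex-1-yn-3-one (2.6 equiv)
Product: 32 7,7'-bis-O-[2-(trimethylsilyl)ethyl] ether of the target, via twofold cycloadduct 30 (not isolated), via bis(aryl silyl ether) 31 (not isolated)
Conditions: 2,6-di-tert-butyl-4-methylpyridine (2.5 equiv), toluene (0.5 M), Ar, 23 → 60 °C; then THF–0.5 M aq citric acid, 23 °C
Reagents that add atoms: none
Why: Proposed new method: diene carbon C6, made nucleophilic by the O5 silyl enol ether and the vinylogous donor O1, attacks the alkoxy-bearing alkyne carbon (future C7), and the resulting allenolate carbon (future C8) closes onto the ketene acetal carbon C8a, either as one asynchronous [4+2] event or as a Mukaiyama–Michael addition followed by ring closure. The closest known reaction type is the Diels–Alder/aromatization of 1-alkoxy-1,3-bis(silyloxy)- and 1,1-dialkoxy-3-silyloxybutadienes with alkynones and acetylenic esters; the donor-substituted alkyne, the phosphate-bearing cyclic ketene acetal and the twofold execution are new. Each benzene ring is closed by an intermolecular six-membered [4+2] closure (bonds C6–C7 and C8–C8a) onto a pyran ring already in place, so the chroman orientation is fixed by connectivity. At C8a adduct 30 (drawn with both halves at the adduct stage, though each half should aromatize as it forms) carries a phosphate beside a tertiary ring alkoxide, so it should ionize only by loss of phosphate to a cation stabilized by O1, O5 and O7, which gives up H6 to the hindered pyridine. Regiochemistry rests on pairing the only nucleophilic diene terminus (C6) with the beta carbon of the ynone, and the (Z) enol ether geometry keeps the bridge carbon on the outside of the s-cis diene. No lasting stereocentre is formed (C6 and C8a become sp2 and the bridge carbon bears two identical arms), and the non-enolizing medium leaves the two (R) centres untouched.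

Step 12
Reactants: 32 7,7'-bis-O-[2-(trimethylsilyl)ethyl] ether of the target
Product: 33 (2R,2'R)-1,1'-[(6-methylheptane-1,1-diyl)bis(5,7-dihydroxy-2,2-dimethylchroman-6,8-diyl)]bis(2-methylbutan-1-one)
Conditions: Bu4NF (6 equiv), THF, Ar, 0 → 23 °C; AcOH
Reagents that add atoms: none
Why: Fluoride attack at silicon triggers Peterson-type fragmentation with loss of ethene and expulsion of the 2-acylphenoxide, while the tertiary chroman ether is inert to fluoride and the ketone, delocalized with the phenoxides, should not be enolized at its alpha carbon.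

## Compound list

1 | 6-methylheptanal | CC(C)CCCCC=O | starting material
2 | diethyl malonate | CCOC(=O)CC(=O)OCC | starting material
3 | diethyl 2-(6-methylheptylidene)propanedioate | CC(C)CCCCC=C(C(=O)OCC)C(=O)OCC | intermediate
4 | tetraethyl 2-(5-methylhexyl)propane-1,1,3,3-tetracarboxylate | CC(C)CCCCC(C(C(=O)OCC)C(=O)OCC)C(C(=O)OCC)C(=O)OCC | intermediate
5 | 2-(5-methylhexyl)propane-1,1,3,3-tetracarboxylic acid | CC(C)CCCCC(C(C(=O)O)C(=O)O)C(C(=O)O)C(=O)O | intermediate
6 | 3-(5-methylhexyl)pentanedioic acid | CC(C)CCCCC(CC(=O)O)CC(=O)O | intermediate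
7 | 3-(5-methylhexyl)pentanedioyl dichloride | CC(C)CCCCC(CC(=O)Cl)CC(=O)Cl | intermediate
8 | N,N'-dimethoxy-N,N'-dimethyl-3-(5-methylhexyl)pentanediamide | CC(C)CCCCC(CC(=O)N(C)OC)CC(=O)N(C)OC | intermediate
9 | ethyl 5-oxohexanoate | CCOC(=O)CCCC(C)=O | starting material
10 | bromomagnesium 6-ethoxy-2-methyl-6-oxohexan-2-olate | CCOC(=O)CCCC(C)(C)[O-].[Mg+2].[Br-] | intermediate
11 | 6,6-dimethyloxan-2-one | CC1(C)CCCC(=O)O1 | intermediate
12 | lithium 6,6-dimethyl-5,6-dihydro-4H-pyran-2-olate | CC1(C)CCC=C([O-])O1.[Li+] | intermediate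
13 | dilithium bis-hemiaminal alkoxide from 8 and two 12 (new centres undefined) | CC(C)CCCCC(CC([O-])(N(C)OC)C1CCC(C)(C)OC1=O)CC([O-])(N(C)OC)C1CCC(C)(C)OC1=O.[Li+].[Li+] | intermediate
14 | 3,3'-[3-(5-methylhexyl)pentanedioyl]bis(6,6-dimethyloxan-2-one), keto/enol and diastereomer mixture | CC(C)CCCCC(CC(=O)C1CCC(C)(C)OC1=O)CC(=O)C1CCC(C)(C)OC1=O | intermediate
15 | 3,3'-[3-(5-methylhexyl)-1,5-bis(trimethylsilyloxy)pentane-1,5-diylidene]bis(6,6-dimethyloxan-2-one), alkene geometry of no consequence | CC(C)CCCCC(CC(O[Si](C)(C)C)=C1CCC(C)(C)OC1=O)CC(O[Si](C)(C)C)=C1CCC(C)(C)OC1=O | intermediate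
16 | dilithium bis-dienolate of 15 | CC(C)CCCCC(/C=C(O[Si](C)(C)C)/C1=C([O-])OC(C)(C)CC1)/C=C(O[Si](C)(C)C)/C1=C([O-])OC(C)(C)CC1.[Li+].[Li+] | intermediate
17 | tetraphenyl {[(1Z,4Z)-3-(5-methylhexyl)-1,5-bis(trimethylsilyloxy)penta-1,4-diene-1,5-diyl]bis(6,6-dimethyl-5,6-dihydro-4H-pyran-3,2-diyl)} bis(phosphate) | CC(C)CCCCC(/C=C(O[Si](C)(C)C)/C1=C(OP(=O)(Oc2ccccc2)Oc2ccccc2)OC(C)(C)CC1)/C=C(O[Si](C)(C)C)/C1=C(OP(=O)(Oc2ccccc2)Oc2ccccc2)OC(C)(C)CC1 | intermediate
18 | 2-(trimethylsilyl)ethanol | C[Si](C)(C)CCO | starting material
19 | trichloroethene | ClC=C(Cl)Cl | starting material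
20 | sodium 2-(trimethylsilyl)ethoxide | C[Si](C)(C)CC[O-].[Na+] | intermediate
21 | dichloroethyne | ClC#CCl | intermediate
22 | [2-(1,2-dichloroethenyloxy)ethyl]trimethylsilane, alkene geometry of no consequence | C[Si](C)(C)CCOC(Cl)=CCl | intermediate
23 | (R)-2-methylbutanoic acid | CC[C@@H](C)C(=O)O | starting material
24 | (R)-1-(1H-imidazol-1-yl)-2-methylbutan-1-one | CC[C@@H](C)C(=O)n1ccnc1 | intermediate
25 | (R)-N-methoxy-N,2-dimethylbutanamide | CC[C@@H](C)C(=O)N(C)OC | intermediate
26 | [2-(chloroethynyloxy)ethyl]trimethylsilane | C[Si](C)(C)CCOC#CCl | intermediate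
27 | lithium [2-(trimethylsilyl)ethoxy]acetylide | C[Si](C)(C)CCOC#[C-].[Li+] | intermediate
28 | lithium hemiaminal alkoxide from 25 and 27 (carbinol centre undefined, side chain R) | C[Si](C)(C)CCOC#CC([O-])(N(C)OC)[C@H](C)CC.[Li+] | intermediate
29 | (R)-4-methyl-1-[2-(trimethylsilyl)ethoxy]hex-1-yn-3-one | C[Si](C)(C)CCOC#CC(=O)[C@H](C)CC | intermediate
30 | twofold cycloadduct, 6,8a-dihydrochroman ketal phosphate in each half (C6 and C8a undefined, side chains R) | CC(C)CCCCC(C1C(O[Si](C)(C)C)=C2CCC(C)(C)OC2(OP(=O)(Oc3ccccc3)Oc3ccccc3)C(C(=O)[C@H](C)CC)=C1OCC[Si](C)(C)C)C1C(O[Si](C)(C)C)=C2CCC(C)(C)OC2(OP(=O)(Oc3ccccc3)Oc3ccccc3)C(C(=O)[C@H](C)CC)=C1OCC[Si](C)(C)C | intermediate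
31 | 5,5'-bis-O-trimethylsilyl-7,7'-bis-O-[2-(trimethylsilyl)ethyl] ether of the target | CC[C@@H](C)C(=O)c1c(OCC[Si](C)(C)C)c(C(CCCCC(C)C)c2c(OCC[Si](C)(C)C)c(C(=O)[C@H](C)CC)c3OC(C)(C)CCc3c2O[Si](C)(C)C)c(O[Si](C)(C)C)c2CCC(C)(C)Oc12 | intermediate
32 | 7,7'-bis-O-[2-(trimethylsilyl)ethyl] ether of the target (5- and 5'-hydroxyl free) | CC[C@@H](C)C(=O)c1c(OCC[Si](C)(C)C)c(C(CCCCC(C)C)c2c(OCC[Si](C)(C)C)c(C(=O)[C@H](C)CC)c3OC(C)(C)CCc3c2O)c(O)c2CCC(C)(C)Oc12 | intermediate
33 | (2R,2'R)-1,1'-[(6-methylheptane-1,1-diyl)bis(5,7-dihydroxy-2,2-dimethylchroman-6,8-diyl)]bis(2-methylbutan-1-one) | CC[C@@H](C)C(=O)c1c(O)c(C(CCCCC(C)C)c2c(O)c3c(c(C(=O)[C@H](C)CC)c2O)OC(C)(C)CC3)c(O)c2c1OC(C)(C)CC2 | target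

## Step count

Total step count: 12.
Longest linear sequence: 8 steps (steps 1, 2, 3, 5, 6, 7, 11, 12).

## Steps most likely to fail

**1. Step 11.**
- What may go wrong:
  - The donor-substituted alkyne may react too slowly with a diene whose ketene acetal is attenuated by the phosphate.
  - Conjugate addition at C6 may stop short of ring closure through silyl transfer to the allenolate.
  - Retro-ene fragmentation of the ynol ether may set in if more heat is needed.
  - Crowding at the bridge carbon may stall the second annulation.
- Fallback (known chemistry, from 23 and 1, back at 33):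
  - 23 is converted with (COCl)2 into (R)-2-methylbutanoyl chloride F1.
  - F1 acylates phloroglucinol under Friedel–Crafts conditions (AlCl3, CH2Cl2–MeNO2) to (R)-2-methyl-1-(2,4,6-trihydroxyphenyl)butan-1-one F2.
  - Acid-catalysed chroman annulation with 2-methylbut-3-en-2-ol (BF3·OEt2, dioxane), followed by separation from the 6-acyl regioisomer, gives (R)-1-(5,7-dihydroxy-2,2-dimethylchroman-8-yl)-2-methylbutan-1-one F3.
  - Two equivalents of F3 are condensed at their free C6 with aldehyde 1 (piperidinium acetate, EtOH). This is a Knoevenagel-type condensation to an ortho-quinone methide followed by conjugate addition of the second nucleus, and it gives 33.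
  - The price is the loss of the built-in control of chroman orientation.

**2. Step 7.**
- What may go wrong:
  - The twofold gamma-deprotonation may be incomplete.
  - Excess amide base may cause oxygen-to-carbon phosphoryl migration.
  - The silyl enol ethers may hydrolyse during isolation.
- Fallback (from 15, back at 31):
  - The second stage is run with silicon instead of phosphorus (LiN(iPr)2, then Me3SiCl). This is the standard preparation of such dienes and gives the tetrakis(trimethylsilyloxy) bis-diene F4.
  - F4 is combined with 29 as in step 11 to give the twofold mixed alkyl silyl ketal adduct F5.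
  - Protic work-up of F5 would be expected to open the pyran rings. F5 is therefore treated in the same flask, before any proton source is admitted, with DBU at low temperature.
  - Deprotonation at C6, which is vinylogous to the ketone, then expels the better nucleofuge, trimethylsilanolate, by an E1cB pathway and gives 31.

**3. Step 5.**
- What may go wrong:
  - Proton transfer may occur between the lactone enolate and the alpha-methylene groups of the amide.
  - The lactone enolate may self-condense on warming.
  - The second acylation may stall.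
- Fallback (from 8, back at 14):
  - 8 is reduced with iBu2AlH (THF, −78 °C) to 3-(5-methylhexyl)pentanedial F6.
  - F6 undergoes a fast twofold aldol addition with enolate 12 at −78 °C to the bis(beta-hydroxy lactone) F7.
  - Oxidation of both carbinols with Dess–Martin periodinane gives 14.

## Further compounds

F1 | step 11 | (R)-2-methylbutanoyl chloride | CC[C@@H](C)C(=O)Cl
F2 | step 11 | (R)-2-methyl-1-(2,4,6-trihydroxyphenyl)butan-1-one | CC[C@@H](C)C(=O)c1c(O)cc(O)cc1O
F3 | step 11 | (R)-1-(5,7-dihydroxy-2,2-dimethylchroman-8-yl)-2-methylbutan-1-one | CC[C@@H](C)C(=O)c1c(O)cc(O)c2CCC(C)(C)Oc12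
F4 | step 7 | (1Z,4Z)-tetrakis(trimethylsilyloxy) bis-diene, silyl analogue of 17 | CC(C)CCCCC(/C=C(O[Si](C)(C)C)/C1=C(O[Si](C)(C)C)OC(C)(C)CC1)/C=C(O[Si](C)(C)C)/C1=C(O[Si](C)(C)C)OC(C)(C)CC1
F5 | step 7 | twofold cycloadduct of F4 and 29, mixed alkyl silyl ketal at each C8a (C6 and C8a undefined) | CC(C)CCCCC(C1C(O[Si](C)(C)C)=C2CCC(C)(C)OC2(O[Si](C)(C)C)C(C(=O)[C@H](C)CC)=C1OCC[Si](C)(C)C)C1C(O[Si](C)(C)C)=C2CCC(C)(C)OC2(O[Si](C)(C)C)C(C(=O)[C@H](C)CC)=C1OCC[Si](C)(C)C
F6 | step 5 | 3-(5-methylhexyl)pentanedial | CC(C)CCCCC(CC=O)CC=O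
F7 | step 5 | 3,3'-[1,5-dihydroxy-3-(5-methylhexyl)pentane-1,5-diyl]bis(6,6-dimethyloxan-2-one), diastereomer mixture | CC(C)CCCCC(CC(O)C1CCC(C)(C)OC1=O)CC(O)C1CCC(C)(C)OC1=O
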